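    pre-initiator → initiator (k1 = 3.62 × 10⁻⁴ s⁻¹)
    protic impurity + free monomer → quenched substrate (k2 = 0.00342 L mol⁻¹ s⁻¹)
    free monomer + living end → monomer in chains + living end, rate k3*[living end]*[free monomer] (k3 = 0.164 L mol⁻¹ s⁻¹)
    initiator + stray impurity → spent initiator (k4 = 0.472 L mol⁻¹ s⁻¹)
    living end + transfer agent → dead chain (k5 = 0.00367 L mol⁻¹ s⁻¹)
    free monomer + initiator → living end + monomer in chains (k6 = 0.0144 L mol⁻¹ s⁻¹)

free monomer 1.5 M; transfer agent 0.450 M; protic impurity 0.450 M; pre-initiator 150 mM; stray impurity 120 mM; time 2.0 h

- average number of monomer units in a chain (chains begun, living or dead) at 2.0 h
- part of the free monomer that has reacted at 2.0 h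

- the average divides the monomer in chains by the number of chains begun, living and dead together
- run time (flask): 2.0 h

I began from a ratio in this flask: a living end grows at 0.164 L mol⁻¹ s⁻¹ times [free monomer] and dies at 0.00367 L mol⁻¹ s⁻¹ times [transfer agent], so [living end] cancels from the ratio of the two, and as long as free monomer is spent on growth and [transfer agent] stays at a fixed value, ln[free monomer] falls by a fixed step per dead chain, however fast the flask runs. I let the protic impurity take its charge first, which left 1.05 M of free monomer for chains. By 2.0 h the pre-initiator should have delivered 0.139 M of initiator, and I gave free monomer a share of it (a selectivity) of 0.211 against the stray impurity, frozen at those concentrations, which made 0.0293 M of chains, all counted as dead. That is far less than the 0.450 M of transfer agent, so I held [transfer agent] at its charge.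

Everything then folds into one number Λ, the growth constant times the chains over the transfer constant times [transfer agent], which counts the e-foldings of free monomer the chains can carry before dying: 2.91. It gave 96.2% reacted and 33.9 units per chain. One number was enough for the conversion, where an error in the share is damped by the small exponential, but the chain length takes that error whole, so I trusted it less.

The forecast said 37 units and 93%, on the ground that “The stray impurity takes most of the initiator”, which my share bears out, although its two numbers differ from mine.

The flask gave 39.7 units and 94.6%. It kept less of its free monomer, 5.4%, than of its transfer agent, 95%. Read from that free monomer, the flask's own Λ was 2.56, below my 2.91.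

For the neighbour with 0.060 M of pre-initiator, at the same share, Λ scales to 1.16, which gives 78.1% reacted and 61.6 units per chain; the neighbour flask gave 74.7% and 67.0.

The numbers of this flask come from no measurement.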